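The route rests on disconnecting the C8–OMe bond of ring A in a flavanone that already carries the (2S) centre and every other oxygen. In ring A, C8 lies para to the C5 oxygen and is the only position the target oxygenates beyond the natural 5,7 pattern. Anodic oxidation of the free C5 phenol in methanol therefore puts two methoxy groups on C8 in one operation, giving the p-quinone monoketal without touching ring C or C2. The precursor is (S)-5-hydroxy-7,3',4'-trimethoxyflavanone, reached by base-free O-methylation of (S)-hesperetin. Zinc reduction of the ketal and methylation of the C5 phenol finish the synthesis.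

Key step: step 2

Remark: flavanone numbering is used (ring A benzo ring, ring B the 2-aryl group, ring C the pyranone), and commercial (S)-hesperetin is assumed to be configurationally pure at C2, to be confirmed by chiral HPLC before use.

Step 1
Reactants: 1 (S)-hesperetin; 2 trimethylsilyldiazomethane; 3 methanol
Product: 5 (S)-2-(3,4-dimethoxyphenyl)-5-hydroxy-7-methoxychroman-4-one, via 7-O-methylhesperetin 4 (not isolated)
Conditions: TMSCHN2 (2 M in hexanes, 5 equiv, in portions), MeOH/toluene, 0 °C → rt; AcOH quench
Reagents that add atoms: trimethylsilyldiazomethane, C[Si](C)(C)C=[N+]=[N-]
Why: O-methylation of phenols by a diazoalkane (diazomethane released from the silyl reagent by methanol): the acidic C7 phenol and then the ring B C3' phenol protonate the reagent and are methylated, whereas the C5 phenol, held in a six-membered hydrogen bond to the C4 carbonyl, reacts far more slowly, and since no base is present the β-aryloxy ketone of ring C cannot open, so C2 stays S and no stereocentre is formed.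

Step 2
Reactants: 5 (S)-2-(3,4-dimethoxyphenyl)-5-hydroxy-7-methoxychroman-4-one; 3 methanol
Product: 7 (S)-2-(3,4-dimethoxyphenyl)-7,8,8-trimethoxy-2,3-dihydro-4H-chromene-4,5(8H)-dione, via 5-hydroxy-7,8-dimethoxy flavanone 6 (not isolated)
Conditions: graphite anode, Pt cathode, undivided cell, LiClO4 (0.1 M), 2,6-lutidine (3 equiv), MeOH, 0 °C, anode potential held at the foot of the phenol wave, 4–4.5 F/mol
Reagents that add atoms: methanol, CO
Why: Anodic two-electron oxidation of the C5 phenol, with 2,6-lutidine taking the proton, gives a ring A phenoxonium ion that methanol captures at C8, para to the C5 oxygen, and tautomerisation gives the 8-methoxy phenol 6; as a p-methoxyphenol, 6 is oxidised at a lower potential than 5, and its phenoxonium ion, now stabilised by the C8 methoxy group, takes up a second methanol at C8 to give the 8,8-dimethyl ketal 7, which as a cross-conjugated enedione is electron-poor and should not be oxidised further. The closest known reaction type is the anodic methoxylation of para-unsubstituted phenols in methanol/LiClO4 to 4,4-dimethoxycyclohexa-2,5-dienones (p-quinone monoketals). No ring is closed; two C8–O bonds are formed. No stereocentre is created, since C8 carries two identical methoxy groups, and C2 should stay S because the lutidine/lutidinium buffer keeps the medium near neutral (protons released at the anode are discharged as H2 at the cathode), so C3 is not enolised and ring C does not open. The step needs capture at C8 and not at C6, and oxidation of ring A and not of the dimethoxyphenyl ring B: the first rests on the para relation of C8 to the C5 oxygen, where phenoxonium ions are preferentially captured (capture at C6 would pass through the less stable linearly conjugated dienone), reinforced in the second stage by the methoxy group already on C8; the second rests on the free C5 hydroxyl, which makes base-assisted, proton-coupled oxidation available to ring A only, so that at the chosen potential the aryl ether ring B should not yet be oxidised.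

Step 3
Reactants: 7 (S)-2-(3,4-dimethoxyphenyl)-7,8,8-trimethoxy-2,3-dihydro-4H-chromene-4,5(8H)-dione
Product: 6 (S)-2-(3,4-dimethoxyphenyl)-5-hydroxy-7,8-dimethoxychroman-4-one
Conditions: Zn dust (5 equiv), AcOH/THF, 0 °C → rt
Reagents that add atoms: none
Why: Dissolving-metal reduction (reductive aromatisation of a p-quinone monoketal): zinc transfers two electrons to the cross-conjugated enedione, one C8 methoxy group leaves as methanol and ring A returns as the 5-hydroxy-8-methoxy arene, while the C4 aryl ketone and the C2–O1 bond are inert to zinc in acetic acid at this temperature, so C2 is unchanged and no stereocentre is formed.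

Step 4
Reactants: 6 (S)-2-(3,4-dimethoxyphenyl)-5-hydroxy-7,8-dimethoxychroman-4-one; 8 iodomethane
Product: 9 (S)-2-(3,4-dimethoxyphenyl)-5,7,8-trimethoxychroman-4-one
Conditions: MeI (10 equiv), Ag2O (3 equiv), 4 Å MS, CH2Cl2, rt, dark
Reagents that add atoms: iodomethane, CI
Why: Purdie methylation (Ag2O-assisted SN2 O-alkylation): silver activates iodomethane and takes up iodide while the oxide accepts the phenolic proton, so the chelated C5 phenol is methylated without a soluble base that could enolise C3 and open ring C by retro-oxa-Michael elimination, and C2 therefore keeps its S configuration with no stereocentre formed.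

Compound list
1 | (S)-hesperetin, (2S)-5,7-dihydroxy-2-(3-hydroxy-4-methoxyphenyl)chroman-4-one | COc1ccc([C@@H]2CC(=O)c3c(O)cc(O)cc3O2)cc1O | starting material
2 | trimethylsilyldiazomethane | C[Si](C)(C)C=[N+]=[N-] | starting material
3 | methanol | CO | starting material
4 | 7-O-methylhesperetin, (2S)-5-hydroxy-2-(3-hydroxy-4-methoxyphenyl)-7-methoxychroman-4-one | COc1ccc([C@@H]2CC(=O)c3c(O)cc(OC)cc3O2)cc1O | intermediate
5 | (S)-2-(3,4-dimethoxyphenyl)-5-hydroxy-7-methoxychroman-4-one | COc1ccc([C@@H]2CC(=O)c3c(O)cc(OC)cc3O2)cc1OC | intermediate
6 | (S)-2-(3,4-dimethoxyphenyl)-5-hydroxy-7,8-dimethoxychroman-4-one | COc1ccc([C@@H]2CC(=O)c3c(O)cc(OC)c(OC)c3O2)cc1OC | intermediate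
7 | (S)-2-(3,4-dimethoxyphenyl)-7,8,8-trimethoxy-2,3-dihydro-4H-chromene-4,5(8H)-dione | COc1ccc([C@@H]2CC(=O)C3=C(O2)C(OC)(OC)C(OC)=CC3=O)cc1OC | intermediate
8 | iodomethane | CI | starting material
9 | (S)-2-(3,4-dimethoxyphenyl)-5,7,8-trimethoxychroman-4-one | COc1ccc([C@@H]2CC(=O)c3c(OC)cc(OC)c(OC)c3O2)cc1OC | target

Total step count: 4. Longest linear sequence: 4 steps (1 → 5 → 7 → 6 → 9).

Steps most likely to fail

Step 2. What may go wrong: electron transfer from the dimethoxyphenyl ring B may compete, including oxidation at the benzylic C2–H. Methanol may be captured ortho at C6. The anode may foul through phenol coupling, and ring C may open in a basic layer at the cathode. Fallback, setting out from 5: the electrode is given up for a stoichiometric trivalent-iodine oxidant, PhI(OAc)2 (2.2–2.5 equiv) in MeOH at 0 °C to rt. The phenol first exchanges an acetate on iodine, so oxidation is delivered through the C5 oxygen alone; ring B has no free hydroxyl and cannot engage, and the medium is weakly acidic, not basic. Two such oxidative dearomatisation cycles with methanol capture at C8 (a known route from para-unsubstituted phenols to p-quinone monoketals) give 7 directly, and the route is rejoined at 7 before step 3. This fallback makes no new compound (F0).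

Step 4. What may go wrong: alkylation of the chelated phenol may be slow. On forcing, enolisation at C3 followed by retro-oxa-Michael opening of ring C would erode the C2 configuration and divert material to open-chain products. Fallback, setting out from 6: the ketone is taken out of play before the alkylation. NaBH4 (MeOH/THF, 0 °C) reduces C4 to (2S,4S)-2-(3,4-dimethoxyphenyl)-7,8-dimethoxychromane-4,5-diol F1. The 2,4-cis isomer is expected from axial hydride delivery, and the C4 epimer would serve equally because C4 is oxidised again. Without the carbonyl the C5 phenol is no longer chelated and there is no enolisable β-aryloxy ketone, so MeI/K2CO3 in acetone at rt should give (2S,4S)-2-(3,4-dimethoxyphenyl)-5,7,8-trimethoxychroman-4-ol F2. F2 is kept free of acid, since the electron-rich benzylic alcohol ionises readily. MnO2 in CH2Cl2 at rt then oxidises the benzylic alcohol back to the ketone and the route is rejoined at 9.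

Step 1. What may go wrong: methylation of the weakly acidic ring B phenol may stay incomplete, or the C5 phenol may be slowly methylated when the reagent is forced. Fallback, setting out from 1: Mitsunobu reaction with methanol (PPh3, diisopropyl azodicarboxylate, MeOH, 2.2 equiv each, THF, 0 °C to rt). Here the phenols act as nucleophiles toward a methoxyphosphonium ion. The free C7 and C3' phenols should react, while the chelated C5 phenol does not protonate the betaine and is left. No free base is present, so C2 is not at risk, and the route is rejoined at 5 before step 2. This fallback makes no new compound (F0).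

Further compounds
F0 | step 2 | none | none
F1 | step 4 | (2S,4S)-2-(3,4-dimethoxyphenyl)-7,8-dimethoxychromane-4,5-diol | COc1ccc([C@@H]2C[C@H](O)c3c(O)cc(OC)c(OC)c3O2)cc1OC
F2 | step 4 | (2S,4S)-2-(3,4-dimethoxyphenyl)-5,7,8-trimethoxychroman-4-ol | COc1ccc([C@@H]2C[C@H](O)c3c(OC)cc(OC)c(OC)c3O2)cc1OC
F0 | step 1 | none | none
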